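Slowness is what I have to price here: the last of the left-handed substrate leaves late, so I count its fall in powers of ten.

| flask | left-handed substrate | right-handed substrate | gas | free catalyst | temperature | remark | time |
|---|---|---|---|---|---|---|---|
| north | 0.020 M | 0.020 M | 3 mM (held) | 0.20 mM | 25 °C | run made earlier |  |
| east | 0.020 M | 0.020 M | 3 mM (held) | 0.30 mM | 36 °C | run made earlier |  |
| Sunday's | 0.020 M | 0.020 M | 3.0 mM (held) | 0.40 mM |  | at 20 °C throughout | 6.0 d |
| Tuesday's | 0.020 M | 0.020 M | 3.0 mM (held) | 0.40 mM |  | at 40 °C until 30 h, from then on at 20 °C | 4.0 d |

| run | time / d | left-handed product / % | left-handed substrate / % |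
|---|---|---|---|
| north | 0.500 | 7.2 | 41.7 |
| north | 1.04 | 15.9 | 34.5 |
| north | 1.67 | 24.7 | 25.0 |
| north | 4.00 | 46.1 | 4.1 |
| north | 6.00 | 49.7 | 1.6 |
| east | 0.250 | 5.8 | 43.1 |
| east | 0.833 | 22.0 | 27.0 |
| east | 1.67 | 38.1 | 11.6 |
| east | 2.50 | 47.4 | 1.1 |
| east | 3.00 | 49.7 | 0 |

(readings scatter by 1 percentage point)

- free catalyst is single-handed; left-handed substrate and right-handed substrate are mirror images of each other, charged as a racemate, each of them at the stated concentration
- at the start none of coupling partner is dissolved
- what may be going on: free catalyst + left-handed substrate <-> catalyst intermediate A; gas <-> coupling partner; coupling partner + catalyst intermediate A -> free catalyst + left-handed product; free catalyst + right-handed substrate <-> catalyst intermediate B; coupling partner + catalyst intermediate B -> free catalyst + right-handed product; 2 coupling partner -> self-condensation product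

* which of the two ends with the higher amount of left-handed product, in percent of the left-handed substrate and right-handed substrate together charged ("neither" if they lie within 2 percentage points) (Sunday's / Tuesday's / neither)
* left-handed product at the end, in percent of the left-handed substrate and right-handed substrate together charged, Sunday's
* left-handed product at the end, in percent of the left-handed substrate and right-handed substrate together charged, Tuesday's

The ledger of left-handed substrate, the limiting reagent for left-handed product, opens at 50.0% of the charge. One entry is what stands free, another is what catalyst intermediate A holds, and the rest is left-handed product. In Sunday's and Tuesday's, catalyst intermediate A can hold at most 1.00% on this scale, since that is the catalyst charged. So the free entry is the one to reckon.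

The north run shows 4.1% free at 4.00 d, which is 1.09 powers of ten down. If speed goes with catalyst, that means 1.84 d per power of ten at 0.40 mM. The east run, read the same way at 2.50 d, gives 1.13 d, though its 1.1% is hardly above the scatter. I stretch the logarithm of that ratio across temperature. The decade time, the days from the charge per power of ten of left-handed substrate, is then 2.30 d at 20 °C and 0.948 d at 40 °C.

Sunday's therefore has 2.61 powers of ten in hand and Tuesday's 2.52. These leave about 0.122% and 0.152% free. Even with the full 1.00% held as well, Tuesday's falls short of the ceiling by less than the margin of 2 percentage points, and Sunday's does too. I expect neither to win.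

The forecast, reckoned on rates rather than on tails, says neither, with 49.9% for Sunday's and 49.9% for Tuesday's, and adds “I see no sign of catalyst death”.

    free catalyst + left-handed substrate ⇌ catalyst intermediate A (K = 130 /M, k = 317 /M/min, Ea = 37.0 kJ/mol, ΔH = −30.0 kJ/mol)
    gas ⇌ coupling partner, rate k2*(csat - [coupling partner]) (kL = 0.00704 /min)
    coupling partner + catalyst intermediate A → free catalyst + left-handed product (k = 60.7 /M/min, Ea = 60.0 kJ/mol)
    free catalyst + right-handed substrate ⇌ catalyst intermediate B (K = 111 /M, k = 330 /M/min, Ea = 58.0 kJ/mol, ΔH = 7.00 kJ/mol)
    coupling partner + catalyst intermediate B → free catalyst + right-handed product (k = 25.3 /M/min, Ea = 42.0 kJ/mol)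
    2 coupling partner → self-condensation product (k = 0.245 /M/min, Ea = 64.0 kJ/mol)
    (constants at 40 °C)

Sunday's ends at 50.0% of left-handed product and Tuesday's at 50.0%, so the answer is neither. Tuesday's still holds 0.0124% of left-handed substrate at 4.00 d, which is 3.61 powers of ten down, against my 2.52. During its stretch at 20 °C, Tuesday's left-handed substrate goes from 12.4% at 1.25 d to 0.0124% at 4.00 d, which is one power of ten in 0.917 d, shorter than my decade time of 2.30 d.

The numbers in the tables come from a simulation for an exercise, and the scatter is random.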